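The decalin is cut across ring B at C5–C6 and C9–C10 (eudesmane numbering), which reveals ring A as a quinone: C1 (CHBr) and C4 (carbinol) flank the C5/C10 ring fusion just as the two carbonyls of 2-methoxy-5-methylbenzoquinone flank its methyl-bearing double bond, and the C6 oxygen lies trans to the C10 methyl, as in the endo adduct of a 1-oxygenated butadiene. One enantioselective Diels–Alder reaction therefore closes ring B, forms both bonds and creates C5, C6 and C10 (C5 is epimerised afterwards). Its precursors are the methoxy-methylquinone and an (E)-1-silyloxybutadiene; all later stereocentres are relayed from the adduct.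

Key step: step 2

Remark on numbering: eudesmane numbering is used throughout, also for the quinone-derived ring (C1 CHBr, C4 carbinol, C5/C10 ring fusion, C6 CHOAc, C7 CH-iPr); β is the face of the C10 methyl.

Assumption 1: the diene oxygen is carried as a TBS ether and not as the acetate of the target, because an acyloxy group at C6, β to the C4 ketone, would be expelled (E1cB) during the C5 equilibration and must come off before the O6 tether is built in any case; the acetate is put on in step 12.

Assumption 2: the route is written for the enantiomer of the BINOL-derived titanium catalyst that gives the (4aR,5S,8aR) adduct; the sense of induction depends only on the ligand antipode.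

Step 1
Reactants: 1 (E)-but-2-enal (crotonaldehyde)
Product: 2 (E)-1-(tert-butyldimethylsilyloxy)buta-1,3-diene
Conditions: TBSOTf, Et3N, Et2O, 0 °C → rt; distillation
Reagents that add atoms: tert-butyldimethylsilyl trifluoromethanesulfonate, CC(C)(C)[Si](C)(C)OS(=O)(=O)C(F)(F)F
Why: Soft enolisation of the O-activated enal at the γ-carbon by triethylamine gives the silyl dienol ether (silyl enol ether formation), the 1E isomer being expected to predominate and the 1Z isomer being inert in the next step.

Step 2
Reactants: 3 2-methoxy-5-methyl-1,4-benzoquinone; 2 (E)-1-(tert-butyldimethylsilyloxy)buta-1,3-diene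
Product: 4 cis-fused endo adduct (4aR,5S,8aR)-5-(tert-butyldimethylsilyloxy)-3-methoxy-8a-methyl-4a,5,8,8a-tetrahydronaphthalene-1,4-dione (6α-OTBS; 5β-H; 10β-CH3)
Conditions: BINOL/TiCl2(OiPr)2 (15 mol%, MS 4 Å then filtered; ligand antipode chosen to furnish the (4aR,5S,8aR) adduct), toluene–CH2Cl2, −40 → −20 °C
Reagents that add atoms: none
Why: Two-point coordination of titanium to the C3 methoxy oxygen and the adjacent, non-vinylogous C4 carbonyl lowers the LUMO of the methyl-bearing C5=C10 alkene, which undergoes a concerted but asynchronous normal-demand [4+2] cycloaddition with the silyloxydiene, the bond from the unsubstituted diene terminus to C10 being the more advanced. The closest known reaction type is the BINOL–titanium(IV)-catalysed Diels–Alder reaction of quinones with 1-acyloxy- and 1-alkoxybutadienes. Ring B closes by intermolecular suprafacial [4+2] addition that forms C5–C6 and C9–C10 together, so the ring fusion is cis (C5–H and C10–CH3 on one face). C6 is set by the endo transition state, which puts the diene oxygen on the face opposite to the C5 hydrogen and the C10 methyl, and the absolute configuration of all three centres is set by the BINOL antipode shielding one face of the chelated quinone. Site selectivity rests on the methoxy group, which turns C2=C3 into an unreactive vinylogous ester, and regioselectivity rests on C4=O being the controlling carbonyl, so that C10 is the electrophilic β-carbon and the oxygen-bearing diene carbon ends on C5 (ortho orientation). A monodentate Lewis acid would instead bind the more basic C1 vinylogous-ester carbonyl and invert this orientation, which is why a chelating titanium catalyst is specified.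

Step 3
Reactants: 4 cis-fused endo adduct
Product: 5 trans-fused adduct (4aS,5S,8aR)-5-(tert-butyldimethylsilyloxy)-3-methoxy-8a-methyl-4a,5,8,8a-tetrahydronaphthalene-1,4-dione (5α-H)
Conditions: DBU (0.2 equiv), THF, 0 °C → rt; chromatography, recovered 4 recycled
Reagents that add atoms: none
Why: C5–H is the only enolisable hydrogen of the enedione, so catalytic DBU should equilibrate the ring fusion through the C4–C5 enolate (base-mediated cis-to-trans epimerisation of a quinone Diels–Alder adduct) toward the trans isomer, in which C4 and the C6 oxygen are both equatorial on ring B, while a silanolate is too poor a leaving group for E1cB loss of O6 to compete.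

Step 4
Reactants: 5 trans-fused adduct
Product: 7 (4aS,5S,8aR)-5-(tert-butyldimethylsilyloxy)-8a-methyl-2,3,4a,5,8,8a-hexahydronaphthalene-1,4-dione, via 3-methoxy dione 6 (not isolated)
Conditions: SmI2 (4.5 equiv), MeOH, THF, −78 °C; aq. NH4Cl
Reagents that add atoms: none
Why: Samarium diiodide first saturates the electron-poor C2=C3 bond of the enedione and then cleaves the C3–OMe bond of the resulting α-methoxy ketone through the C4 ketyl (reductive cleavage of α-heterosubstituted ketones), the samarium enolate being formed toward C3 so that the C5 configuration is not touched.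

Step 5
Reactants: 7 silyloxy dione
Product: 8 (4aS,5S,8aR)-5-hydroxy-8a-methyl-2,3,4a,5,8,8a-hexahydronaphthalene-1,4-dione (6α-OH)
Conditions: HF·pyridine, THF, 0 °C → rt
Reagents that add atoms: none
Why: Fluoride-driven cleavage of the Si–O bond under acidic, non-enolising conditions (silyl ether deprotection) frees the 6α-hydroxyl without risk of retro-aldol or elimination at the β-hydroxy ketone.

Step 6
Reactants: 8 hydroxy dione; 9 ethyl 1-propenyl ether
Product: 10 bromoacetal (4aS,5S,8aR)-5-(2-bromo-1-ethoxypropoxy)-8a-methyl-2,3,4a,5,8,8a-hexahydronaphthalene-1,4-dione (side-chain diastereomers)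
Conditions: NBS, CH2Cl2, −40 → 0 °C
Reagents that add atoms: N-bromosuccinimide, O=C1CCC(=O)N1Br
Why: NBS brominates the electron-rich enol ether at its β-carbon and the resulting oxocarbenium ion is captured by the C6 hydroxyl (Ueno–Stork haloacetalisation), the configuration of the two new side-chain centres being irrelevant because both are erased later.

Step 7
Reactants: 10 bromoacetal
Product: 11 tricyclic acetal: trans-10β-methyldecalin-1,4-dione whose O6 (α) and C7 (α) are bridged by CH(OEt)–CH(CH3) (cis-fused 2-ethoxy-3-methyloxolane; epimers at the two oxolane carbons)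
Conditions: Bu3SnH (syringe pump), AIBN (cat.), benzene, 80 °C
Reagents that add atoms: none
Why: Bromine abstraction gives a secondary radical that closes 5-exo-trig onto C7 (Ueno–Stork radical cyclisation), the short tether from the α-oriented O6 allowing only a cis-fused oxolane and so fixing the new C7–C bond α, after which the C8 radical is reduced by the stannane and the two ketones stay untouched.

Step 8
Reactants: 11 tricyclic acetal
Product: 12 4-methylene tricyclic acetal (C1 ketone kept)
Conditions: Cp2TiMe2 (1.3 equiv), toluene, 65 °C, dark
Reagents that add atoms: dimethyltitanocene, [CH3-].[CH3-].[Ti+4].c1cc[cH-]c1.c1cc[cH-]c1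
Why: Thermally generated Cp2Ti=CH2 converts the C4 carbonyl into the exocyclic methylene through an oxatitanacyclobutane (Petasis methylenation) without base, so C5 cannot epimerise, and with a small excess it should react at C4 only because the C1 carbonyl is flanked by the quaternary C10.

Step 9
Reactants: 12 4-methylene tricyclic acetal
Product: 13 tertiary alcohol (4α-OH; 4β-CH3; C1 ketone and acetal kept)
Conditions: Co(acac)2 (20 mol%), PhSiH3, O2 (1 atm), THF, rt; then PPh3, aq. work-up
Reagents that add atoms: dioxygen, O=O
Why: Cobalt-hydride hydrogen-atom transfer to the CH2 terminus gives the tertiary C4 radical, which is trapped by O2 and reduced to the alcohol (Mukaiyama hydration, Markovnikov), oxygen entering from the α face because the β (axial) face is 1,3-diaxial to the C10 methyl, which gives 4α-OH and 4β-CH3.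

Step 10
Reactants: 13 tertiary alcohol
Product: 14 dithiolane diol: 4α,6α-dihydroxy-4β,10β-dimethyl-7α-[1-(1,3-dithiolan-2-yl)ethyl]-trans-decalin-1-one
Conditions: HS(CH2)2SH, BF3·OEt2, CH2Cl2, −40 → 0 °C
Reagents that add atoms: ethane-1,2-dithiol, SCCS
Why: Boron trifluoride ionises the mixed acetal and the dithiol replaces both C–O bonds (transthioacetalisation), opening the oxolane to the dithiolane and freeing the 6α-hydroxyl, while the hindered C1 ketone and the tertiary alcohol should survive at low temperature.

Step 11
Reactants: 14 dithiolane diol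
Product: 15 4α,6α-dihydroxy-7α-isopropyl-4β,10β-dimethyl-trans-decalin-1-one
Conditions: Raney Ni (W-2, acetone-deactivated), EtOH, rt
Reagents that add atoms: none
Why: Raney nickel hydrogenolyses both C–S bonds (Mozingo desulfurisation), turning the dithiolane carbon into the second methyl of the isopropyl group, whose central carbon thereby stops being a stereocentre, and acetone-deactivated catalyst should leave the C1 ketone alone.

Step 12
Reactants: 15 dihydroxy ketone
Product: 16 6α-acetoxy-4α-hydroxy-7α-isopropyl-4β,10β-dimethyl-trans-decalin-1-one
Conditions: Ac2O, pyridine, DMAP (cat.), CH2Cl2, 0 °C → rt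
Reagents that add atoms: acetic anhydride, CC(=O)OC(C)=O
Why: DMAP-catalysed acylation esterifies the secondary, equatorial 6α-hydroxyl, whereas the tertiary 4α-hydroxyl is inert under these conditions.

Step 13
Reactants: 16 acetoxy ketone
Product: 18 vinyl bromide (1-bromo-1(2)-ene; 6α-OAc; 4α-OH), via silyl hydrazone 17 (not isolated)
Conditions: TBSNHNHTBS, Sc(OTf)3 (1 mol%), neat, 80 °C; volatiles removed; then Br2, BTMG, CH2Cl2, 0 °C
Reagents that add atoms: bromine, BrBr; 1,2-bis(tert-butyldimethylsilyl)hydrazine, CC(C)(C)[Si](C)(C)NN[Si](C)(C)C(C)(C)C (its atoms stay only in 17)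
Why: Scandium triflate-catalysed condensation gives the N-silyl hydrazone, which bromine and the guanidine base oxidise through the diazoalkane and a bromodiazonium ion to the vinyl bromide with loss of N2 (Barton vinyl halide synthesis in its silyl hydrazone variant), the double bond being forced to C1=C2 because C10 is quaternary.

Step 14
Reactants: 18 vinyl bromide
Product: 19 austradiol acetate
Conditions: Mn(dpm)3 (10 mol%), PhSiH3, TBHP, i-PrOH, rt
Reagents that add atoms: none
Why: Manganese-hydride hydrogen-atom transfer adds H to C2 and the resulting α-bromo C1 radical takes its hydrogen axially from the α face, anti to the C10 methyl (HAT hydrogenation of a haloalkene, thermodynamic stereocontrol), which places bromine equatorial and β and avoids the C–Br hydrogenolysis typical of palladium catalysts.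

Compound list
1 | (E)-but-2-enal (crotonaldehyde) | C/C=C/C=O | starting material
2 | (E)-1-(tert-butyldimethylsilyloxy)buta-1,3-diene | CC(C)(C)[Si](C)(C)O/C=C/C=C | intermediate
3 | 2-methoxy-5-methyl-1,4-benzoquinone | COC1=CC(=O)C(C)=CC1=O | starting material
4 | cis-fused endo adduct, (4aR,5S,8aR)-5-(tert-butyldimethylsilyloxy)-3-methoxy-8a-methyl-4a,5,8,8a-tetrahydronaphthalene-1,4-dione | CC(C)(C)[Si](C)(C)O[C@H]1C=CC[C@@]2(C)C(=O)C=C(OC)C(=O)[C@@H]12 | intermediate
5 | trans-fused adduct, (4aS,5S,8aR) epimer of 4 | CC(C)(C)[Si](C)(C)O[C@H]1C=CC[C@@]2(C)C(=O)C=C(OC)C(=O)[C@H]12 | intermediate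
6 | trans-fused 3-methoxy-2,3-dihydro dione (C3 epimers) | CC(C)(C)[Si](C)(C)O[C@H]1C=CC[C@@]2(C)C(=O)CC(OC)C(=O)[C@H]12 | intermediate (not isolated)
7 | (4aS,5S,8aR)-5-(tert-butyldimethylsilyloxy)-8a-methyl-2,3,4a,5,8,8a-hexahydronaphthalene-1,4-dione | CC(C)(C)[Si](C)(C)O[C@H]1C=CC[C@@]2(C)C(=O)CCC(=O)[C@H]12 | intermediate
8 | (4aS,5S,8aR)-5-hydroxy-8a-methyl-2,3,4a,5,8,8a-hexahydronaphthalene-1,4-dione | O[C@H]1C=CC[C@@]2(C)C(=O)CCC(=O)[C@H]12 | intermediate
9 | ethyl 1-propenyl ether (E/Z mixture) | CC=COCC | starting material
10 | bromoacetal, 6α-O-(2-bromo-1-ethoxypropyl) ether of 8 (side-chain diastereomers) | CCOC(C(C)Br)O[C@H]1C=CC[C@@]2(C)C(=O)CCC(=O)[C@H]12 | intermediate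
11 | tricyclic acetal, trans-10β-methyldecalin-1,4-dione with a cis-fused 2-ethoxy-3-methyloxolane on O6(α)/C7(α) | CCOC1O[C@H]2[C@@H](C1C)CC[C@@]3(C)C(=O)CCC(=O)[C@H]23 | intermediate
12 | 4-methylene analogue of 11 | CCOC1O[C@H]2[C@@H](C1C)CC[C@@]3(C)C(=O)CCC(=C)[C@H]23 | intermediate
13 | 4α-hydroxy-4β-methyl analogue of 11 | CCOC1O[C@H]2[C@@H](C1C)CC[C@@]3(C)C(=O)CC[C@@](C)(O)[C@H]23 | intermediate
14 | 4α,6α-dihydroxy-4β,10β-dimethyl-7α-[1-(1,3-dithiolan-2-yl)ethyl]-trans-decalin-1-one | O[C@H]1[C@@H](C(C)C3SCCS3)CC[C@@]2(C)C(=O)CC[C@@](C)(O)[C@H]12 | intermediate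
15 | 4α,6α-dihydroxy-7α-isopropyl-4β,10β-dimethyl-trans-decalin-1-one | O[C@H]1[C@@H](C(C)C)CC[C@@]2(C)C(=O)CC[C@@](C)(O)[C@H]12 | intermediate
16 | 6α-acetoxy-4α-hydroxy-7α-isopropyl-4β,10β-dimethyl-trans-decalin-1-one | CC(=O)O[C@H]1[C@@H](C(C)C)CC[C@@]2(C)C(=O)CC[C@@](C)(O)[C@H]12 | intermediate
17 | C1 N-(tert-butyldimethylsilyl)hydrazone of 16 | CC(=O)O[C@H]1[C@@H](C(C)C)CC[C@@]2(C)C(=NN[Si](C)(C)C(C)(C)C)CC[C@@](C)(O)[C@H]12 | intermediate (not isolated)
18 | vinyl bromide, 6α-acetoxy-1-bromo-4α-hydroxy-7α-isopropyl-4β,10β-dimethyl-trans-octal-1(2)-ene | CC(=O)O[C@H]1[C@@H](C(C)C)CC[C@@]2(C)C(Br)=CC[C@@](C)(O)[C@H]12 | intermediate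
19 | austradiol acetate (1β-Br, 4α-OH, 4β-CH3, 5α-H, 6α-OAc, 7α-iPr, 10β-CH3) | CC(=O)O[C@H]1[C@@H](C(C)C)CC[C@@]2(C)[C@H](Br)CC[C@@](C)(O)[C@H]12 | target

Total step count: 14. Longest linear sequence: 14 steps (1 → 19); 3 and 9 are purchased and enter at steps 2 and 6.

Steps most likely to fail

Step 2 (key step). What may go wrong: insufficient enantiofacial discrimination at the hindered, methyl-bearing alkene, or Lewis acid-induced cleavage of the silyl dienol ether before cycloaddition. Fallback (resolution in place of asymmetric catalysis): starting again from 3 and 2, the cycloaddition is run without catalyst in toluene at 60–80 °C, where the same site, ortho and endo preferences should hold. This gives adduct 4 together with its mirror image, the enantiomeric adduct F1. Preparative chromatography on a chiral stationary phase (SFC) separates the two, and the route is rejoined at 4.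

Step 3. What may go wrong: an unfavourable position of the cis/trans equilibrium (the preference for trans in angular-methyl adducts is expected to be modest), or loss of the silyloxy group by β-elimination from the enolate. Fallback (the ring fusion is corrected after the O6 tether is in place): starting from 4, the cis series is taken through the conditions of steps 4–7. SmI2 gives the cis 3-methoxy dione F2 (not isolated) and then the cis silyloxy dione F3, HF·pyridine the cis hydroxy dione F4, NBS and 9 the cis bromoacetal F5, and Bu3SnH/AIBN the cis tricyclic acetal F6. F6 is then equilibrated with NaOMe in MeOH at room temperature. O6 is now an acetal oxygen held in a ring and cannot leave, and a cis ring fusion must place either C4 syn-axial to the new C7 carbon or C1 syn-axial to O6, so the trans isomer should gain. The trans epimer is 11, where the route is rejoined; it is methylenated at once (step 8), which removes the epimerisable position.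

Step 14. What may go wrong: loss of bromine (hydrodebromination through a β-bromo radical if hydrogen is transferred to C1 first, or over-reduction), or slow hydrogen-atom transfer to the hindered, electron-poor bromoalkene. Fallback (two bromine atoms installed, one removed afterwards): starting from 16, the silyl hydrazone 17 is made as in step 13 and oxidised with CuBr2 and Et3N in MeOH to the 1,1-dibromide F7 (gem-dihalide synthesis from hydrazones). One bromine is then removed with Bu3SnH (1.0 equiv) and Et3B/air in toluene at −78 °C. The α-bromo C1 radical is the same as in step 14 and should again take hydrogen from the α face, which returns the route at 19.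

Further compounds
F1 | step 2 | enantiomer of adduct 4 | CC(C)(C)[Si](C)(C)O[C@@H]1C=CC[C@]2(C)C(=O)C=C(OC)C(=O)[C@H]12
F2 | step 3 | cis-fused 3-methoxy dione (not isolated) | CC(C)(C)[Si](C)(C)O[C@H]1C=CC[C@@]2(C)C(=O)CC(OC)C(=O)[C@@H]12
F3 | step 3 | cis-fused silyloxy dione | CC(C)(C)[Si](C)(C)O[C@H]1C=CC[C@@]2(C)C(=O)CCC(=O)[C@@H]12
F4 | step 3 | cis-fused hydroxy dione | O[C@H]1C=CC[C@@]2(C)C(=O)CCC(=O)[C@@H]12
F5 | step 3 | cis-fused bromoacetal | CCOC(C(C)Br)O[C@H]1C=CC[C@@]2(C)C(=O)CCC(=O)[C@@H]12
F6 | step 3 | cis-fused tricyclic acetal | CCOC1O[C@H]2[C@@H](C1C)CC[C@@]3(C)C(=O)CCC(=O)[C@@H]23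
F7 | step 14 | 1,1-dibromide, 6α-acetoxy-1,1-dibromo-4α-hydroxy-7α-isopropyl-4β,10β-dimethyl-trans-decalin | CC(=O)O[C@H]1[C@@H](C(C)C)CC[C@@]2(C)C(Br)(Br)CC[C@@](C)(O)[C@H]12
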